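**Retrosynthetic overview**
- The target is unmasked from a tris-benzyl chalcone by one hydrogenation (C=C saturation and loss of three O-benzyl groups); the chalcone comes from a Claisen–Schmidt condensation of a 3-alkylated 2,4-bis(benzyloxy)benzaldehyde with 4'-(benzyloxy)acetophenone.
- Key disconnection: the aryl–CH2 bond of the diol side chain, made by a visible-light nickel/organophotoredox cross-electrophile coupling of 2,4-bis(benzyloxy)-3-iodobenzaldehyde with (R)-2-(oxiran-2-yl)propan-2-ol, opened at its terminal carbon.
- The epoxy alcohol comes in one step from methyl (R)-glycidate (made from L-serine) and MeMgCl; the aryl iodide comes in two steps from 2-iodoresorcinol (O-benzylation, Vilsmeier formylation).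
- Rings: both benzene rings are bought intact and no ring is built; the only ring that changes is the bought oxirane, which is opened in the key step.

Assumption: 2-iodoresorcinol, methyl (2R)-oxirane-2-carboxylate and 4'-(benzyloxy)acetophenone are taken as catalogue compounds, and the target stereocentre is (R), as the SMILES encodes.

**Route**

Step 1
Reactants: 1 2-iodoresorcinol (2-iodobenzene-1,3-diol)
Product: 2 1,3-bis(benzyloxy)-2-iodobenzene
Conditions: BnBr (2.3 equiv), K2CO3 (3 equiv), DMF, 60 °C
Reagents that add atoms: benzyl bromide (BrCc1ccccc1)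
Why: Williamson ether synthesis (phenoxide SN2 on benzyl bromide) caps both phenols with groups that are base- and radical-stable and that fall off in the final hydrogenation without a separate step.

Step 2
Reactants: 2 1,3-bis(benzyloxy)-2-iodobenzene
Product: 4 2,4-bis(benzyloxy)-3-iodobenzaldehyde, via iminium salt 3 (not isolated)
Conditions: POCl3 (1.5 equiv), DMF, 0 to 75 °C; then ice-water, aq NaOH to pH 7
Reagents that add atoms: N,N-dimethylformamide (CN(C)C=O); water (O)
Why: Vilsmeier–Haack formylation, in which the chloroiminium ion attacks the only activated position (ortho to one benzyloxy group and para to the other, the remaining CH being meta to both), as in the formylation of 1,2,3-trimethoxybenzene, and water hydrolyses iminium salt 3 to the aldehyde.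

Step 3
Reactants: 5 methyl (2R)-oxirane-2-carboxylate (methyl (R)-glycidate)
Product: 7 2-[(2R)-oxiran-2-yl]propan-2-ol, via epoxy ketone 6 (not isolated)
Conditions: MeMgCl (2.1 equiv), THF, −78 °C, 1 h; then satd aq NH4Cl at −78 °C; careful distillation
Reagents that add atoms: methylmagnesium chloride (C[Mg]Cl)
Why: Double Grignard addition to the ester through ketone 6, where at −78 °C both carbonyls react far faster than the oxirane (the chloride Grignard and cold quench limit halide opening and Payne migration), and the bought stereocentre keeps all four of its bonds.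

Step 4
Reactants: 4 2,4-bis(benzyloxy)-3-iodobenzaldehyde; 7 2-[(2R)-oxiran-2-yl]propan-2-ol (2.0 equiv)
Product: 9 2,4-bis(benzyloxy)-3-[(2R)-2,3-dihydroxy-3-methylbutyl]benzaldehyde, via iodohydrin 8 (not isolated)
Conditions: NiBr2·MeOCH2CH2OMe (10 mol %), 4,4'-dimethoxy-2,2'-bipyridine (12 mol %), 4CzIPN (2,4,5,6-tetrakis(carbazol-9-yl)isophthalonitrile, 3 mol %), Et3N·HI (0.5 equiv), Et3N (3 equiv), DMA, 450 nm LEDs, 30 °C, 24 h; then dilute aq NaOH wash
Reagents that add atoms: none
Why: Proposed new method: a titanium-free, iodide-relay nickel/organophotoredox cross-electrophile coupling of a 2,6-dialkoxyaryl iodide with an unprotected chiral 2,3-epoxy alcohol — Et3N·HI opens the oxirane of 7 reversibly by SN2 at the unhindered CH2 to give iodohydrin 8, the α-aminoalkyl radical formed from Et3N after photo-oxidation by excited 4CzIPN (or a univalent nickel species) abstracts the iodine atom to leave a primary β-hydroxyalkyl radical, this radical is trapped by the aryl–nickel iodide formed by oxidative addition of zerovalent nickel into the C–I bond of 4, and reductive elimination from trivalent nickel forms the aryl–CH2 bond while the reduced photocatalyst returns nickel to its low-valent state; the C–O bond at the stereocentre is never broken and the radical sits one carbon away, so the (R) centre bought in 5 is carried over unchanged, and the closest known reaction type is the nickel/photoredox (and nickel/iodide reductive) cross-electrophile coupling of aryl halides with simple aliphatic epoxides, which has not been shown for a hydroxyl-bearing glycidol-type epoxide or a di-ortho-oxygenated aryl halide.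

Step 5
Reactants: 9 2,4-bis(benzyloxy)-3-[(2R)-2,3-dihydroxy-3-methylbutyl]benzaldehyde; 10 1-[4-(benzyloxy)phenyl]ethan-1-one (4'-(benzyloxy)acetophenone)
Product: 12 (E)-3-{2,4-bis(benzyloxy)-3-[(2R)-2,3-dihydroxy-3-methylbutyl]phenyl}-1-[4-(benzyloxy)phenyl]prop-2-en-1-one, via aldol adduct 11 (not isolated)
Conditions: KOH (50% aq, 3 equiv), EtOH–THF 2:1, rt, 24 h
Reagents that add atoms: none
Why: Claisen–Schmidt condensation, in which the enolate of 10 adds to the non-enolisable aldehyde and aldol adduct 11 loses water by E1cB to give the conjugated (E)-enone, while the diol, the benzyl ethers and the remote stereocentre are inert to aqueous base.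

Step 6
Reactants: 12 (E)-3-{2,4-bis(benzyloxy)-3-[(2R)-2,3-dihydroxy-3-methylbutyl]phenyl}-1-[4-(benzyloxy)phenyl]prop-2-en-1-one
Product: 14 3-{2,4-dihydroxy-3-[(2R)-2,3-dihydroxy-3-methylbutyl]phenyl}-1-(4-hydroxyphenyl)propan-1-one (target), via tribenzyl dihydrochalcone 13 (not isolated)
Conditions: H2 (1 atm), 10% Pd/C, EtOAc–MeOH 1:1, rt; stopped after uptake of 4 equiv H2
Reagents that add atoms: none
Why: Heterogeneous catalytic hydrogenation saturates the enone C=C first (13) and then hydrogenolyses the three O-benzyl bonds, while the aryl ketone and the non-benzylic secondary and tertiary alcohols (the stereocentre is homobenzylic) survive under neutral conditions at 1 atm.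

**Compound list**
1 | 2-iodoresorcinol (2-iodobenzene-1,3-diol) | Oc1cccc(O)c1I | starting material
2 | 1,3-bis(benzyloxy)-2-iodobenzene | Ic1c(OCc2ccccc2)cccc1OCc1ccccc1 | intermediate
3 | {[2,4-bis(benzyloxy)-3-iodophenyl]methylidene}dimethylammonium chloride (iminium salt, formed in the flask in step 2) | C[N+](C)=Cc1ccc(OCc2ccccc2)c(I)c1OCc1ccccc1.[Cl-] | intermediate
4 | 2,4-bis(benzyloxy)-3-iodobenzaldehyde | O=Cc1ccc(OCc2ccccc2)c(I)c1OCc1ccccc1 | intermediate
5 | methyl (2R)-oxirane-2-carboxylate | COC(=O)[C@H]1CO1 | starting material
6 | 1-[(2R)-oxiran-2-yl]ethan-1-one (formed in the flask in step 3) | CC(=O)[C@H]1CO1 | intermediate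
7 | 2-[(2R)-oxiran-2-yl]propan-2-ol | CC(C)(O)[C@H]1CO1 | intermediate
8 | (2S)-1-iodo-3-methylbutane-2,3-diol (formed in the flask in step 4; same spatial arrangement as 7, the descriptor changes only because CH2I outranks the carbinol carbon) | CC(C)(O)[C@H](O)CI | intermediate
9 | 2,4-bis(benzyloxy)-3-[(2R)-2,3-dihydroxy-3-methylbutyl]benzaldehyde | CC(C)(O)[C@H](O)Cc1c(OCc2ccccc2)ccc(C=O)c1OCc1ccccc1 | intermediate
10 | 1-[4-(benzyloxy)phenyl]ethan-1-one | CC(=O)c1ccc(OCc2ccccc2)cc1 | starting material
11 | 3-{2,4-bis(benzyloxy)-3-[(2R)-2,3-dihydroxy-3-methylbutyl]phenyl}-1-[4-(benzyloxy)phenyl]-3-hydroxypropan-1-one (both epimers at the new carbinol; formed in the flask in step 5) | CC(C)(O)[C@H](O)Cc1c(OCc2ccccc2)ccc(C(O)CC(=O)c2ccc(OCc3ccccc3)cc2)c1OCc1ccccc1 | intermediate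
12 | (E)-3-{2,4-bis(benzyloxy)-3-[(2R)-2,3-dihydroxy-3-methylbutyl]phenyl}-1-[4-(benzyloxy)phenyl]prop-2-en-1-one | CC(C)(O)[C@H](O)Cc1c(OCc2ccccc2)ccc(/C=C/C(=O)c2ccc(OCc3ccccc3)cc2)c1OCc1ccccc1 | intermediate
13 | 3-{2,4-bis(benzyloxy)-3-[(2R)-2,3-dihydroxy-3-methylbutyl]phenyl}-1-[4-(benzyloxy)phenyl]propan-1-one (formed in the flask in step 6) | CC(C)(O)[C@H](O)Cc1c(OCc2ccccc2)ccc(CCC(=O)c2ccc(OCc3ccccc3)cc2)c1OCc1ccccc1 | intermediate
14 | 3-{2,4-dihydroxy-3-[(2R)-2,3-dihydroxy-3-methylbutyl]phenyl}-1-(4-hydroxyphenyl)propan-1-one | CC(C)(O)[C@H](O)Cc1c(O)ccc(CCC(=O)c2ccc(O)cc2)c1O | target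

**Step count**
Total steps: 6. Longest linear sequence: 5 (steps 1, 2, 4, 5 and 6 from 2-iodoresorcinol); step 3 is a one-step branch. The benzyl ethers cost one step to put on and none to remove.

**Steps most likely to fail, with fallbacks**

Step 4 (the proposed coupling) is the main risk. The aryl–nickel species is flanked by two benzyloxy groups, so radical capture may be slow. That would leave room for proto-deiodination, 1,5-hydrogen transfer from an O-CH2Ph group, or β-hydroxy elimination of the alkyl fragment. The iodide rather than the bromide and the small, electron-rich bipyridine are chosen to help. Titanium co-catalysts are left out on purpose, because trivalent titanium would open the oxirane at the stereocentre and destroy it. The fallback uses known organomagnesium/copper chemistry, sets out from 4 and 7 and comes back at 9. Aldehyde 4 is converted with HC(OMe)3 and catalytic TsOH in MeOH into 1,3-bis(benzyloxy)-4-(dimethoxymethyl)-2-iodobenzene F1. Alcohol 7 is silylated (TMSCl, imidazole, CH2Cl2) to trimethyl({2-[(2R)-oxiran-2-yl]propan-2-yl}oxy)silane F2. Iodine–magnesium exchange on F1 with i-PrMgCl·LiCl (THF, −30 °C) gives [2,6-bis(benzyloxy)-3-(dimethoxymethyl)phenyl]magnesium chloride F3. With CuI (10 mol %), F3 opens F2 by SN2 at the terminal CH2 (−30 to 0 °C) to give (2R)-1-[2,6-bis(benzyloxy)-3-(dimethoxymethyl)phenyl]-3-methyl-3-[(trimethylsilyl)oxy]butan-2-ol F4. Stirring F4 with 1 M HCl in THF at rt removes the acetal and the silyl ether and delivers 9.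

Step 2 may be sluggish, because the ring is a hindered diether carrying an inductively withdrawing iodine. Forcing it risks loss of a benzyl group next to the iminium or loss of iodine. The fallback changes the order and the type of formylation, sets out from 1 and comes back at 4. Free 2-iodoresorcinol is ortho-formylated through its magnesium phenoxide (MgCl2, Et3N, paraformaldehyde, MeCN, reflux; basic, so no acid-induced iodine migration) to give 2,4-dihydroxy-3-iodobenzaldehyde F5. F5 is then bis-O-benzylated (BnBr, K2CO3, DMF, 60 °C) to 4.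

Step 6 can over-run. The aryl ketone may be reduced, or the freed ortho-phenol may close onto the ketone and be reduced on to a flavan. The fallback separates the two events, sets out from 12 and comes back at 14. The enone is reduced 1,4 with [(Ph3P)CuH]6 in toluene–THF at rt, and 13 is isolated. Its benzyl ethers are then removed by transfer hydrogenolysis (Pd(OH)2/C, 1,4-cyclohexadiene, EtOH, rt), which leaves aryl ketones alone. This path passes only through 13, already in the compound list, so it adds no new compound (none, F0).

Further compounds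
F1 | step 4 | 1,3-bis(benzyloxy)-4-(dimethoxymethyl)-2-iodobenzene | COC(OC)c1ccc(OCc2ccccc2)c(I)c1OCc1ccccc1
F2 | step 4 | trimethyl({2-[(2R)-oxiran-2-yl]propan-2-yl}oxy)silane | CC(C)(O[Si](C)(C)C)[C@H]1CO1
F3 | step 4 | [2,6-bis(benzyloxy)-3-(dimethoxymethyl)phenyl]magnesium chloride | COC(OC)c1ccc(OCc2ccccc2)c([Mg]Cl)c1OCc1ccccc1
F4 | step 4 | (2R)-1-[2,6-bis(benzyloxy)-3-(dimethoxymethyl)phenyl]-3-methyl-3-[(trimethylsilyl)oxy]butan-2-ol | CC(C)(O[Si](C)(C)C)[C@H](O)Cc1c(OCc2ccccc2)ccc(C(OC)OC)c1OCc1ccccc1
F5 | step 2 | 2,4-dihydroxy-3-iodobenzaldehyde | O=Cc1ccc(O)c(I)c1O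
F0 | step 6 | none | none
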